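**Retrosynthetic overview**

1. Locants follow the 2H-chromene numbering of the target (O1, C2, C3, C4, C4a, C5 to C8, C8a); ring A is the hexasubstituted phloroglucinol ring, ring B the pyran ring, ring C the 4-hydroxyphenyl ring. The last step frees the ring C phenol of 14 from its tosylate.
2. Ring B is closed last, by the C4–C4a bond, from an aryl 1,1-dimethylpropargyl ether on O1 (propargyl Claisen shift, 1,5-hydrogen shift, 6π oxa-electrocyclisation). In the same heating the C8 prenyl group arrives from a 1,1-dimethylallyl ether on O7 by an allyl Claisen shift, so the precursor 10 is an acyclic bis-ether with bare C4a and C8.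
3. Enabling feature: O1 (on C8a) is para to the aroyl-bearing C6, its two ortho carbons C4a and C8 are the only unsubstituted carbons of ring A and are mirror-related in the benzophenone, and the oxygens on C5 and C7 both end as free OH. Either of these oxygens may therefore carry the allyl group, and once C8 is filled only C4a is left for the propargyl shift.
4. 10 comes from triol 6 by two ordered O-alkylations: first the oxygen para to the carbonyl (copper-catalysed propargylation), then one of the two equivalent ortho oxygens (palladium-catalysed tert-prenylation).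
5. 6 comes from phloroglucinol and 4-cyanophenyl tosylate by Hoesch acylation; rings A and C are bought, ring B is the only ring formed.

Key step: step 5

Assumption: tert-butyl 2-methylbut-3-en-2-yl carbonate (9) is taken as a commercial reagent for O-tert-prenylation.

**Step 1**
Reactants: 1 4-hydroxybenzonitrile; 2 4-methylbenzenesulfonyl chloride
Product: 3 4-cyanophenyl 4-methylbenzenesulfonate
Conditions: Et3N, DMAP (cat.), CH2Cl2, 0 °C to rt
Reagents that add atoms: 4-methylbenzenesulfonyl chloride (2), Cc1ccc(cc1)S(=O)(=O)Cl
Why: Sulfonylation of a phenol; the aryl tosylate should survive the acid of step 2, the bases and zerovalent palladium of steps 3 and 4 and the heat of step 5, and is the only protecting group of the route.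

**Step 2**
Reactants: 3 4-cyanophenyl 4-methylbenzenesulfonate; 4 phloroglucinol
Product: 6 4-(2,4,6-trihydroxybenzoyl)phenyl 4-methylbenzenesulfonate, via ketiminium chloride 5 (not isolated)
Conditions: ZnCl2, HCl (g), Et2O, 0 °C to rt; then H2O, 100 °C
Reagents that add atoms: water, O
Why: Hoesch acylation, in which the nitrilium species from 3 attacks one of the three equivalent carbons of phloroglucinol, the precipitating ketiminium salt prevents a second acylation, and hydrolysis gives the aryl ketone.

**Step 3**
Reactants: 6 4-(2,4,6-trihydroxybenzoyl)phenyl 4-methylbenzenesulfonate; 7 3-chloro-3-methylbut-1-yne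
Product: 8 4-{2,6-dihydroxy-4-[(2-methylbut-3-yn-2-yl)oxy]benzoyl}phenyl 4-methylbenzenesulfonate
Conditions: 7 (1.1 equiv), DBU (1.2 equiv), CuCl2·2H2O (1 mol %), MeCN, 0 °C
Reagents that add atoms: 3-chloro-3-methylbut-1-yne (7), CC(C)(Cl)C#C
Why: Copper-catalysed propargylic etherification of a phenol with a tertiary propargyl chloride (through a copper acetylide), expected at the hydroxyl para to the carbonyl because it is the most acidic one and the only one not hydrogen-bonded to the ketone.

**Step 4**
Reactants: 8 4-{2,6-dihydroxy-4-[(2-methylbut-3-yn-2-yl)oxy]benzoyl}phenyl 4-methylbenzenesulfonate; 9 tert-butyl 2-methylbut-3-en-2-yl carbonate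
Product: 10 4-{2-hydroxy-6-[(2-methylbut-3-en-2-yl)oxy]-4-[(2-methylbut-3-yn-2-yl)oxy]benzoyl}phenyl 4-methylbenzenesulfonate
Conditions: 9 (1.5 equiv), Pd(PPh3)4 (5 mol %), 4 Å MS, THF, 0 °C, short reaction time; cold filtration through silica, product kept below 25 °C and used at once
Reagents that add atoms: tert-butyl 2-methylbut-3-en-2-yl carbonate (9), CC(C)(C)OC(=O)OC(C)(C)C=C
Why: Tsuji–Trost-type decarboxylative O-allylation, in which the phenoxide attacks the more substituted terminus of the 1,1-dimethylallyl palladium cation to give the kinetic tertiary ether; the two hydroxyls of 8 are equivalent, so monoalkylation gives one compound, and the last, chelated hydroxyl should react much more slowly.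

**Step 5**
Reactants: 10 4-{2-hydroxy-6-[(2-methylbut-3-en-2-yl)oxy]-4-[(2-methylbut-3-yn-2-yl)oxy]benzoyl}phenyl 4-methylbenzenesulfonate
Product: 14 4'-O-tosylvismiaphenone E, via C-prenyl propargyl ether 11 (not isolated), via allenylphenol 12 (not isolated), via ortho-quinone methide 13 (not isolated)
Conditions: PhNEt2 (degassed), Ar, 110 °C, then 185 °C
Reagents that add atoms: none
Why: On warming, the aryl 1,1-dimethylallyl ether undergoes the aromatic Claisen [3,3] shift to its only free ortho carbon (future C8; the other ortho carbon bears the aroyl group) and enolises to 11, a reaction known to run well below the temperature that the propargyl ether needs. At the higher temperature the aryl 1,1-dimethylpropargyl ether of 11 shifts [3,3] to the one ortho carbon that still carries hydrogen, which forms the C4–C4a bond; enolisation gives allenylphenol 12, a 1,5-hydrogen shift gives the Z ortho-quinone methide 13, and a thermal disrotatory 6π oxa-electrocyclisation re-joins O1 to C2. The closest known reactions are the Claisen rearrangement of aryl 1,1-dimethylallyl ethers to ortho-prenylphenols and the thermal conversion of aryl 1,1-dimethylpropargyl ethers into 2,2-dimethyl-2H-chromenes, both standard on acylphloroglucinol ethers. Ring B is closed by this pericyclic sequence, which amounts to a 6-endo hydroarylation of the alkyne with C4–C4a as the only new bond of the ring, and no stereocentre is formed. The step needs site selectivity between C4a and C8 for the two migrating groups; this is secured by the order of events (the allyl shift fills C8 first, at the lower temperature) and by the aroyl group blocking the remaining ortho site, while the weakly basic amine solvent should suppress acid-catalysed cyclisation of the ortho-prenylphenol to a chroman.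

**Step 6**
Reactants: 14 4'-O-tosylvismiaphenone E
Product: 15 vismiaphenone E
Conditions: KOH (5 equiv), MeOH/H2O, 60 °C, Ar; then dilute aq. HCl
Reagents that add atoms: none
Why: Alkaline S–O cleavage of an aryl sulfonate activated by the para carbonyl group; chromene, prenyl group and ketone are stable to hydroxide, and air is excluded to protect the phenoxides.

**Compound list**

1 | 4-hydroxybenzonitrile | N#Cc1ccc(O)cc1 | starting material
2 | 4-methylbenzenesulfonyl chloride | Cc1ccc(cc1)S(=O)(=O)Cl | starting material
3 | 4-cyanophenyl 4-methylbenzenesulfonate | Cc1ccc(cc1)S(=O)(=O)Oc1ccc(cc1)C#N | intermediate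
4 | phloroglucinol (benzene-1,3,5-triol) | Oc1cc(O)cc(O)c1 | starting material
5 | ketiminium chloride of 6: 4-[iminio(2,4,6-trihydroxyphenyl)methyl]phenyl 4-methylbenzenesulfonate chloride | Cc1ccc(cc1)S(=O)(=O)Oc1ccc(cc1)C(=[NH2+])c1c(O)cc(O)cc1O.[Cl-] | intermediate (not isolated)
6 | 4-(2,4,6-trihydroxybenzoyl)phenyl 4-methylbenzenesulfonate | Cc1ccc(cc1)S(=O)(=O)Oc1ccc(cc1)C(=O)c1c(O)cc(O)cc1O | intermediate
7 | 3-chloro-3-methylbut-1-yne | CC(C)(Cl)C#C | starting material
8 | 4-{2,6-dihydroxy-4-[(2-methylbut-3-yn-2-yl)oxy]benzoyl}phenyl 4-methylbenzenesulfonate | Cc1ccc(cc1)S(=O)(=O)Oc1ccc(cc1)C(=O)c1c(O)cc(OC(C)(C)C#C)cc1O | intermediate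
9 | tert-butyl 2-methylbut-3-en-2-yl carbonate | CC(C)(C)OC(=O)OC(C)(C)C=C | starting material
10 | 4-{2-hydroxy-6-[(2-methylbut-3-en-2-yl)oxy]-4-[(2-methylbut-3-yn-2-yl)oxy]benzoyl}phenyl 4-methylbenzenesulfonate | Cc1ccc(cc1)S(=O)(=O)Oc1ccc(cc1)C(=O)c1c(O)cc(OC(C)(C)C#C)cc1OC(C)(C)C=C | intermediate
11 | 4-{2,6-dihydroxy-3-(3-methylbut-2-en-1-yl)-4-[(2-methylbut-3-yn-2-yl)oxy]benzoyl}phenyl 4-methylbenzenesulfonate (C-prenyl propargyl ether) | Cc1ccc(cc1)S(=O)(=O)Oc1ccc(cc1)C(=O)c1c(O)cc(OC(C)(C)C#C)c(CC=C(C)C)c1O | intermediate (not isolated)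
12 | 4-[2,4,6-trihydroxy-3-(3-methylbuta-1,2-dien-1-yl)-5-(3-methylbut-2-en-1-yl)benzoyl]phenyl 4-methylbenzenesulfonate (allenylphenol) | Cc1ccc(cc1)S(=O)(=O)Oc1ccc(cc1)C(=O)c1c(O)c(C=C=C(C)C)c(O)c(CC=C(C)C)c1O | intermediate (not isolated)
13 | ortho-quinone methide: ring A as a 2,4-dihydroxy-cyclohexa-2,4-dienone bearing the aroyl group, the prenyl group and a Z-configured exocyclic 3-methylbut-2-enylidene group next to the ring carbonyl | Cc1ccc(cc1)S(=O)(=O)Oc1ccc(cc1)C(=O)C1=C(O)/C(=C/C=C(C)C)C(=O)C(CC=C(C)C)=C1O | intermediate (not isolated)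
14 | 4'-O-tosylvismiaphenone E: 4-{[5,7-dihydroxy-2,2-dimethyl-8-(3-methylbut-2-en-1-yl)-2H-chromen-6-yl]carbonyl}phenyl 4-methylbenzenesulfonate | Cc1ccc(cc1)S(=O)(=O)Oc1ccc(cc1)C(=O)c1c(O)c(CC=C(C)C)c2OC(C)(C)C=Cc2c1O | intermediate
15 | vismiaphenone E | CC(C)=CCc1c(O)c(C(=O)c2ccc(O)cc2)c(O)c2c1OC(C)(C)C=C2 | target

**Totals**

Total step count: 6. Longest linear sequence: 6 steps (from 4-hydroxybenzonitrile). The target has no stereocentre; the only stereochemical element on the way is the Z geometry of the transient 13, which the intramolecular hydrogen shift sets.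

**Steps most likely to fail**

Step 4. The chelated, hindered hydroxyl may be allylated too slowly, the kinetic tertiary ether may re-ionise on palladium and isomerise to the linear prenyl ether, and zerovalent palladium may engage the terminal alkyne. The fallback delivers the prenyl group from the para oxygen before the propargyl group is placed there. It sets out from 8. Semihydrogenation of the alkyne (H2, Pd/CaCO3 poisoned with Pb(OAc)2, quinoline, EtOAc, rt) should give the tertiary allyl ether 4-{2,6-dihydroxy-4-[(2-methylbut-3-en-2-yl)oxy]benzoyl}phenyl 4-methylbenzenesulfonate F1. Its Claisen rearrangement (toluene, 110 °C) to either of the two equivalent ortho carbons should give the C-prenyl triol 4-[2,4,6-trihydroxy-3-(3-methylbut-2-en-1-yl)benzoyl]phenyl 4-methylbenzenesulfonate F2. Renewed propargylation of the para oxygen with 7 (DBU, CuCl2·2H2O cat., MeCN, 0 °C) comes back to the route at 11, which is then heated as in the second stage of step 5.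

Step 5. The two sigmatropic shifts may not stay ordered (a propargyl shift to the carbon that the allyl group needs), the tertiary allyl ether may lose isoprene instead of rearranging, and the ortho-prenylphenol may cyclise to a chroman at the higher temperature. The fallback separates the two events and brings in the prenyl group by direct C-alkylation. It sets out from 8. Heating of this symmetric propargyl ether alone (PhNEt2, 185 °C) should give a single chromene, 4-[(5,7-dihydroxy-2,2-dimethyl-2H-chromen-6-yl)carbonyl]phenyl 4-methylbenzenesulfonate F3. Nuclear prenylation of its only free ring carbon, C8, with 1-bromo-3-methylbut-2-ene (DBU, THF, 0 °C to rt) comes back to the route at 14.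

Step 3. The ambident phloroglucinolate may be alkylated a second time at oxygen or at carbon, and conversion may stay incomplete at the stoichiometry that avoids this. The fallback masks the two carbonyl-flanking hydroxyls as esters so that only the para oxygen can react. It sets out from 6. Peracetylation (Ac2O, pyridine, rt) should give the triacetate 2-{4-[(4-methylbenzenesulfonyl)oxy]benzoyl}benzene-1,3,5-triyl triacetate F4. Selective removal of the acetate para to the carbonyl (PhSH, imidazole, N-methylpyrrolidinone, 0 °C) should give the 4-hydroxy diacetate F5. Propargylation of its single free hydroxyl with 7 (DBU, CuCl2·2H2O cat., MeCN, 0 °C) should give the propargyl ether diacetate F6. Mild methanolysis (K2CO3, MeOH, 0 °C) comes back to the route at 8.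

**Further compounds**

F1 | step 4 | 4-{2,6-dihydroxy-4-[(2-methylbut-3-en-2-yl)oxy]benzoyl}phenyl 4-methylbenzenesulfonate | Cc1ccc(cc1)S(=O)(=O)Oc1ccc(cc1)C(=O)c1c(O)cc(OC(C)(C)C=C)cc1O
F2 | step 4 | 4-[2,4,6-trihydroxy-3-(3-methylbut-2-en-1-yl)benzoyl]phenyl 4-methylbenzenesulfonate | Cc1ccc(cc1)S(=O)(=O)Oc1ccc(cc1)C(=O)c1c(O)cc(O)c(CC=C(C)C)c1O
F3 | step 5 | 4-[(5,7-dihydroxy-2,2-dimethyl-2H-chromen-6-yl)carbonyl]phenyl 4-methylbenzenesulfonate | Cc1ccc(cc1)S(=O)(=O)Oc1ccc(cc1)C(=O)c1c(O)cc2OC(C)(C)C=Cc2c1O
F4 | step 3 | 2-{4-[(4-methylbenzenesulfonyl)oxy]benzoyl}benzene-1,3,5-triyl triacetate | Cc1ccc(cc1)S(=O)(=O)Oc1ccc(cc1)C(=O)c1c(OC(C)=O)cc(OC(C)=O)cc1OC(C)=O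
F5 | step 3 | 5-hydroxy-2-{4-[(4-methylbenzenesulfonyl)oxy]benzoyl}-1,3-phenylene diacetate | Cc1ccc(cc1)S(=O)(=O)Oc1ccc(cc1)C(=O)c1c(OC(C)=O)cc(O)cc1OC(C)=O
F6 | step 3 | 5-[(2-methylbut-3-yn-2-yl)oxy]-2-{4-[(4-methylbenzenesulfonyl)oxy]benzoyl}-1,3-phenylene diacetate | Cc1ccc(cc1)S(=O)(=O)Oc1ccc(cc1)C(=O)c1c(OC(C)=O)cc(OC(C)(C)C#C)cc1OC(C)=O
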